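Ring B (C2–Ca–Cb–Cc–Cd) carries two adjacent spiro carbons, pinane C2 and ring-A carbon Ca, and its methylene Cd lies on the face of C2 turned away from the C6 CMe2 bridge. Contracting C2, Ca and Cd to a cyclopropane whose Ca is the central carbon of Meldrum's acid gives a strained precursor that is made from (+)-β-pinene with C2 already fixed. One operation, iodide opening at Cd, Michael addition of Ca to (E)-3-methyl-1-nitrobut-1-ene and nitronate alkylation at Cd, inserts Cb–Cc, forms Ca–Cb and Cc–Cd, closes ring B and sets Cb. Denitration, an aldol at Ca and a Dieckmann closure then build ring A.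

Key step: step 6

Atom labels: the pinane is numbered C1–C7, with C6 the CMe2 bridge and C7 the CH2 bridge. Ring B is C2–Ca–Cb(iPr)–Cc–Cd. Ring A is Ca–Ce(=O)–Cf(Me)=Cg(OMe)–Ch(Me)2–Ci(=O).

Stereochemical bookkeeping from the target SMILES:
- Ca is syn and Cd is anti to the C6 bridge.
- On ring B, isopropyl (Cb), Ce (on Ca) and C3 (on C2) share one face. Ci and bridgehead C1 lie on the other.
- The pinane part corresponds to (1R,5R)-β-pinene.

Design remarks:
- The Meldrum's unit is kept in the cyclopropane because its stabilised enolate is the best leaving group for an SN2 opening.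
- Nitro is removed first, under neutral conditions, because base could reverse the Michael bond Ca–Cb.
- The quaternary Ca is rebuilt by aldol addition and oxidation, not by direct acylation with an α-quaternary acyl chloride.

Assumption: (+)-β-pinene of high enantiomeric purity and 4-(2-methylprop-1-enyl)morpholine are taken as purchasable. The ring-A trione is a tautomer mixture and is drawn as the enol that matches the target.

Step 1
Reactants: 1 (1R,5R)-(+)-β-pinene
Product: 3 (1S,5R)-(−)-nopinone, via secondary ozonide 2 (not isolated)
Conditions: O3, CH2Cl2, −78 °C; then Me2S, −78 °C to rt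
Reagents that add atoms: ozone, [O-][O+]=O
Why: Ozonolysis with reductive work-up (Criegee mechanism) cleaves the only C=C bond and leaves C1 and C5 untouched, so 3 keeps the absolute configuration of 1 (the C1 descriptor changes only because the CIP ranking changes).

Step 2
Reactants: 3 (1S,5R)-(−)-nopinone; 4 Meldrum's acid
Product: 5 nopinylidene Meldrum's acid
Conditions: TiCl4, pyridine, THF/CH2Cl2, 0 °C to rt
Reagents that add atoms: none
Why: Knoevenagel condensation in the Lehnert variant, in which pyridine-buffered TiCl4 activates the hindered ketone and binds the water, is established for cyclic and dialkyl ketones with Meldrum's acid and creates no stereocentre.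

Step 3
Reactants: 5 nopinylidene Meldrum's acid
Product: 6 dispiro cyclopropane of C2, Ca and Cd (Cd anti to the C6 bridge)
Conditions: Me3S(O)I, NaH, DMSO, rt; then 5 in THF, 0 °C to rt
Reagents that add atoms: trimethylsulfoxonium iodide, C[S+](C)(C)=O.[I-]
Why: Corey–Chaykovsky cyclopropanation, in which the ylide adds in conjugate fashion to the strongly electrophilic C2 from the face anti to the C6 bridge (the face from which nucleophiles reach nopinone) and the Meldrum's enolate then expels DMSO in a 3-exo-tet closure, places Cd anti and Ca syn to the bridge and so sets C2.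

Step 4
Reactants: 7 isobutyraldehyde; 8 nitromethane
Product: 9 (±)-3-methyl-1-nitrobutan-2-ol
Conditions: KOtBu (cat.), THF/tBuOH, 0 °C
Reagents that add atoms: none
Why: Henry (nitroaldol) reaction under catalytic base, whose racemic carbinol centre is destroyed in step 5.

Step 5
Reactants: 9 (±)-3-methyl-1-nitrobutan-2-ol
Product: 11 (E)-3-methyl-1-nitrobut-1-ene, via mesylate 10 (not isolated)
Conditions: MsCl, Et3N, CH2Cl2, 0 °C
Reagents that add atoms: none
Why: Mesylation followed by E1cB elimination, the standard dehydration of β-nitro alcohols, gives the conjugated nitroalkene as the more stable E isomer.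

Step 6
Reactants: 6 dispiro cyclopropane of C2, Ca and Cd; 11 (E)-3-methyl-1-nitrobut-1-ene
Product: 14 ring-B nitro adduct (spiro Meldrum's unit on Ca; isopropyl on Cb on the C3 face; nitro on Cc trans to it), via iodomagnesium enolate 12 (not isolated), via iodo nitronate 13 (not isolated)
Conditions: MgI2 (1 equiv), 4 Å MS, THF, 60 °C, slow addition of 11 (2 equiv)
Reagents that add atoms: none
Why: Proposed new method: iodide from THF-solvated MgI2 attacks Cd, the only unsubstituted cyclopropane carbon, in an SN2 homoconjugate opening that breaks Ca–Cd and leaves the four bonds of C2 intact; enolate 12 then adds through Ca to Cb of 11, and the nitronate carbon Cc of 13 displaces iodide from Cd, which returns MgI2 and lets the released ring strain pay for the crowded Ca–Cb bond. The closest known reaction types are the MgI2-promoted ring expansion of spiro-activated cyclopropanes by imines, homoconjugate additions to cyclopropane-1,1-dicarbonyl compounds and Michael-initiated ring closures in which a nitronate carbon displaces a halide; a nitroalkene as the two-atom partner of such a cyclopropane has not been shown. Ring B closes in the 5-exo-tet mode, and C-alkylation is preferred because O-alkylation would demand a seven-membered cyclic nitronate. Cb is controlled by a Curtin–Hammett situation: ring opening and Michael addition are reversible, and the slow closure selects the adduct whose isopropyl group sits pseudo-equatorial on the C3 face of the forming ring, away from bridgehead C1 and its bridges. Cc forms with nitro trans to isopropyl for the same steric reason, can relax to that arrangement through its acidic C–H, and is erased in step 7. The step needs attack at Cd instead of ionisation at tertiary C2 (which would unravel the cyclobutane), secured by the soft nucleophile, the donor solvent and the W-shaped Meldrum's unit that cannot chelate magnesium, and it needs closure to outrun oligomerisation of 11, secured by slow addition of this β-branched nitroalkene.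

Step 7
Reactants: 14 ring-B nitro adduct
Product: 15 denitrated ring-B Meldrum's compound (Cc = CH2)
Conditions: Bu3SnH, AIBN, toluene, reflux
Reagents that add atoms: none
Why: Tin hydride radical denitration of a secondary nitroalkane runs under neutral conditions, which avoids base-induced retro-Michael cleavage of Ca–Cb, and the Cc radical is not adjacent to the cyclobutane, so C2 and Cb stay untouched.

Step 8
Reactants: 15 denitrated ring-B Meldrum's compound
Product: 17 methyl ester with hydrogen on Ca (epimer mixture at Ca), via malonic half-ester 16 (not isolated)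
Conditions: NaOMe, MeOH, reflux; cold aq. HCl work-up; then DMSO, 130 °C
Reagents that add atoms: sodium methoxide, C[O-].[Na+]
Why: Alkoxide opening of a 5,5-disubstituted Meldrum's acid with loss of acetone gives the malonic half-ester, whose thermal decarboxylation through the cyclic six-membered transition state is helped by relief of strain at Ca, and the Ca–H configuration does not matter because Ca is planarised in step 10.

Step 9
Reactants: 18 4-(2-methylprop-1-enyl)morpholine; 19 propionyl chloride
Product: 21 2,2-dimethyl-3-oxopentanal, via acyl iminium chloride 20 (not isolated)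
Conditions: Et2O, 0 °C to reflux; then H2O, rt
Reagents that add atoms: water, O
Why: Stork enamine acylation, in which the β,β-disubstituted aldehyde enamine is acylated at carbon to a quaternary iminium salt that cannot tautomerise and is hydrolysed to the keto aldehyde.

Step 10
Reactants: 17 methyl ester with hydrogen on Ca; 21 2,2-dimethyl-3-oxopentanal
Product: 23 aldol adduct (Ci carbinol on Ca trans to isopropyl; CO2Me = Ce cis to isopropyl; carbinol epimers), via lithium enolate 22 (not isolated)
Conditions: LiN(iPr)2 (LDA), THF, −78 to 0 °C; then 21, −78 °C; AcOH quench at −78 °C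
Reagents that add atoms: none
Why: Aldol addition of a lithium ester enolate to a non-enolisable aldehyde (faster than attack on or deprotonation of the flanked ethyl ketone), in which allylic 1,3-strain in the exocyclic enolate turns the isopropyl group on Cb perpendicular to the enolate plane while C1–H and C3–H2 flank both faces about equally, so Ci bonds to Ca trans to isopropyl and sets Ca, and the carbinol centre is removed in step 11.

Step 11
Reactants: 23 aldol adduct
Product: 24 β-keto ester (Ca bears CO2Me and C(=O)CMe2C(=O)Et)
Conditions: Dess–Martin periodinane, CH2Cl2, rt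
Reagents that add atoms: none
Why: Dess–Martin oxidation under neutral conditions converts the hindered secondary alcohol to the ketone without retro-aldol cleavage and touches no stereocentre, since Ca is quaternary.

Step 12
Reactants: 24 β-keto ester
Product: 25 spiro ring-A trione (drawn as the Cg enol)
Conditions: KOtBu, THF, 0 °C to rt; aq. HCl work-up
Reagents that add atoms: none
Why: Dieckmann-type condensation, known for 2,2-dialkyl-3,5-dioxo esters, in which the only enolisable position (Cf, the CH2 of the ethyl ketone) attacks ester carbon Ce in a 6-(enolendo)-exo-trig closure helped by the two quaternary ring atoms, and deprotonation of the new β-diketone makes it irreversible.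

Step 13
Reactants: 25 spiro ring-A trione
Product: 26 target CNP0307059.1
Conditions: Me2SO4, K2CO3, acetone, reflux
Reagents that add atoms: dimethyl sulfate, COS(=O)(=O)OC
Why: O-Alkylation of a cyclic β-diketone enolate with a hard methylating agent should occur at the oxygen on Cg, flanked only by CMe2, because the oxygen on Ce is buried between isopropyl, C3 and spiro carbon Ca, and this gives the methyl enol ether of the target.

Compound list

1 | (1R,5R)-(+)-β-pinene | C=C1CC[C@@H]2C[C@H]1C2(C)C | starting material
2 | secondary ozonide of 1 (spiro-1,2,4-trioxolane at C2, configuration at C2 irrelevant) | C1OOC2(O1)CC[C@@H]3C[C@H]2C3(C)C | intermediate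
3 | (1S,5R)-(−)-nopinone (6,6-dimethylbicyclo[3.1.1]heptan-2-one) | O=C1CC[C@@H]2C[C@H]1C2(C)C | intermediate
4 | Meldrum's acid (2,2-dimethyl-1,3-dioxane-4,6-dione) | CC1(C)OC(=O)CC(=O)O1 | starting material
5 | nopinylidene Meldrum's acid, 5-[(1S,5R)-6,6-dimethylbicyclo[3.1.1]heptan-2-ylidene]-2,2-dimethyl-1,3-dioxane-4,6-dione | CC1(C)OC(=O)C(=C2CC[C@@H]3C[C@H]2C3(C)C)C(=O)O1 | intermediate
6 | dispiro cyclopropane of pinane C2, Meldrum's C5 (Ca) and CH2 (Cd); Cd anti and Ca syn to the C6 bridge | CC1(C)OC(=O)C2(C(=O)O1)C[C@@]23CC[C@@H]4C[C@H]3C4(C)C | intermediate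
7 | isobutyraldehyde | CC(C)C=O | starting material
8 | nitromethane | C[N+](=O)[O-] | starting material
9 | (±)-3-methyl-1-nitrobutan-2-ol | CC(C)C(O)C[N+](=O)[O-] | intermediate
10 | (±)-3-methyl-1-nitrobutan-2-yl methanesulfonate | CC(C)C(C[N+](=O)[O-])OS(C)(=O)=O | intermediate
11 | (E)-3-methyl-1-nitrobut-1-ene | CC(C)/C=C/[N+](=O)[O-] | intermediate
12 | iodomagnesium enolate of 5-[2-(iodomethyl)pinan-2-yl] Meldrum's acid (CH2I anti to the C6 bridge) | CC1(C)OC(=O)C(=C(O[Mg]I)O1)[C@@]1(CI)CC[C@@H]2C[C@H]1C2(C)C | intermediate
13 | iodomagnesium nitronate of the Michael adduct (Ca–Cb formed, CH2I still open) | CC1(C)OC(=O)C(C(=O)O1)([C@@H](C(C)C)C=[N+]([O-])O[Mg]I)[C@@]1(CI)CC[C@@H]2C[C@H]1C2(C)C | intermediate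
14 | ring-B nitro adduct: cyclopentane C2–Ca–Cb–Cc–Cd, spiro at C2 (pinane) and Ca (Meldrum's C5); isopropyl on the C3 face, nitro on the C1 face | CC1(C)OC(=O)C2(C(=O)O1)[C@@H](C(C)C)[C@H]([N+](=O)[O-])C[C@@]23CC[C@@H]4C[C@H]3C4(C)C | intermediate
15 | denitrated ring-B Meldrum's compound (Cc = CH2) | CC1(C)OC(=O)C2(C(=O)O1)[C@@H](C(C)C)CC[C@@]23CC[C@@H]4C[C@H]3C4(C)C | intermediate
16 | malonic half-ester (CO2Me and CO2H on Ca, both Ca epimers) | COC(=O)C2(C(=O)O)[C@@H](C(C)C)CC[C@@]21CC[C@@H]2C[C@H]1C2(C)C | intermediate
17 | methyl ester with hydrogen on Ca (epimer mixture at Ca) | COC(=O)C2[C@@H](C(C)C)CC[C@@]21CC[C@@H]2C[C@H]1C2(C)C | intermediate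
18 | 4-(2-methylprop-1-enyl)morpholine | CC(C)=CN1CCOCC1 | starting material
19 | propionyl chloride | CCC(=O)Cl | starting material
20 | 4-(2,2-dimethyl-3-oxopentylidene)morpholin-4-ium chloride | CCC(=O)C(C)(C)C=[N+]1CCOCC1.[Cl-] | intermediate
21 | 2,2-dimethyl-3-oxopentanal | CCC(=O)C(C)(C)C=O | intermediate
22 | lithium enolate of 17 (exocyclic at Ca) | COC(O[Li])=C2[C@@H](C(C)C)CC[C@@]21CC[C@@H]2C[C@H]1C2(C)C | intermediate
23 | aldol adduct: Ca bears CO2Me (cis to isopropyl) and CH(OH)CMe2C(=O)Et (trans to isopropyl); carbinol epimers | COC(=O)[C@@]2(C(O)C(C)(C)C(=O)CC)[C@@H](C(C)C)CC[C@@]21CC[C@@H]2C[C@H]1C2(C)C | intermediate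
24 | β-keto ester: Ca bears CO2Me (cis to isopropyl) and C(=O)CMe2C(=O)Et (trans to isopropyl) | COC(=O)[C@@]2(C(=O)C(C)(C)C(=O)CC)[C@@H](C(C)C)CC[C@@]21CC[C@@H]2C[C@H]1C2(C)C | intermediate
25 | spiro ring-A trione, drawn as the Cg enol | OC1=C(C)C(=O)[C@@]2(C(=O)C1(C)C)[C@@H](C(C)C)CC[C@@]21CC[C@@H]2C[C@H]1C2(C)C | intermediate
26 | CNP0307059.1 | COC1=C(C)C(=O)[C@@]2(C(=O)C1(C)C)[C@@H](C(C)C)CC[C@@]21CC[C@@H]2C[C@H]1C2(C)C | target

Total step count: 13
Longest linear sequence: 10 steps (1, 2, 3, 6, 7, 8, 10, 11, 12, 13)

Steps most likely to fail

1. Step 6 (the labelled step).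
- What may go wrong: Lewis-acid ionisation at C2 with rupture of the cyclobutane; stalling of the displacement at the neopentyl-type Cd, so that oligomerisation of the nitroalkene takes over; or poor facial selectivity at Cb.
- Fallback: known chemistry, a polar conjugate addition plus a radical ring closure in place of the anionic cascade. It sets out from 5 and comes back at 15. 4-Methylpent-3-enylmagnesium bromide (from commercial 5-bromo-2-methylpent-2-ene and Mg) would add in conjugate fashion to C2 of 5 from the face anti to the bridge. This gives the 5-(2-homoprenylpinan-2-yl) Meldrum's acid F1, which already holds C2–Cd–Cc–Cb. Mn(OAc)3·2H2O and Cu(OAc)2 in AcOH would oxidise its acidic Ca–H to the Ca radical, which closes ring B by 5-exo-trig addition to Cb. Oxidative elimination of the tertiary radical gives the isopropenyl spiro compound F2. H2 over Pd/C in EtOAc would then saturate the alkene to 15.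

2. Step 10.
- What may go wrong: sluggish deprotonation of the crowded Ca–H, reversal of the aldol addition, or insufficient facial selectivity at Ca.
- Fallback: the quaternary Ca made in step 6 is kept and its two carbonyl groups are told apart, so no bond to Ca has to be formed. It sets out from 15 and comes back at 23. NaOMe in MeOH opens 15 as in step 8, but the half-esters are isolated and separated: the half-ester with the free acid trans to isopropyl F3 and its Ca epimer F4. BH3·SMe2 reduces the acid of F3 beside the ester to the hydroxymethyl ester F5. LiBH4 reduces the ester of the lithium carboxylate of F4 to the hydroxy acid F6, which MeI/K2CO3 esterifies to the same F5, so both epimers converge. Dess–Martin oxidation gives the aldehyde ester F7. A Reformatsky addition of 2-bromo-2-methylpentan-3-one F8 (from 2-methylpentan-3-one and Br2 in AcOH) with Zn in THF forms Ci–Ch and gives 23.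

3. Step 3.
- What may go wrong: deprotonation at C3 by the basic ylide, which forms the extended enolate of 5 and so prevents conjugate addition at the tetrasubstituted C2.
- Fallback: a non-basic cycloaddition and extrusion route. It sets out from 5 and comes back at 6. Ethereal CH2N2 at 0 °C would undergo 1,3-dipolar cycloaddition, its carbon bonding to C2 from the face anti to the bridge and nitrogen bonding to Ca, to give the spiro 1-pyrazoline F9. Photolysis (or gentle heating) would extrude nitrogen with retention to give 6.

Further compounds

F1 | step 6 | 5-[2-(4-methylpent-3-enyl)pinan-2-yl] Meldrum's acid (side chain anti to the C6 bridge) | CC(C)=CCC[C@]1(C2C(=O)OC(C)(C)OC2=O)CC[C@@H]2C[C@H]1C2(C)C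
F2 | step 6 | ring-B spiro Meldrum's compound with isopropenyl on Cb | CC1(C)OC(=O)C2(C(=O)O1)[C@@H](C(C)=C)CC[C@@]23CC[C@@H]4C[C@H]3C4(C)C
F3 | step 10 | half-ester with CO2H trans and CO2Me cis to isopropyl | COC(=O)[C@@]2(C(=O)O)[C@@H](C(C)C)CC[C@@]21CC[C@@H]2C[C@H]1C2(C)C
F4 | step 10 | half-ester with CO2H cis and CO2Me trans to isopropyl | COC(=O)[C@]2(C(=O)O)[C@@H](C(C)C)CC[C@@]21CC[C@@H]2C[C@H]1C2(C)C
F5 | step 10 | hydroxymethyl ester (CH2OH trans, CO2Me cis to isopropyl) | COC(=O)[C@@]2(CO)[C@@H](C(C)C)CC[C@@]21CC[C@@H]2C[C@H]1C2(C)C
F6 | step 10 | hydroxy acid (CH2OH trans, CO2H cis to isopropyl) | OC(=O)[C@@]2(CO)[C@@H](C(C)C)CC[C@@]21CC[C@@H]2C[C@H]1C2(C)C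
F7 | step 10 | aldehyde ester (CHO trans, CO2Me cis to isopropyl) | COC(=O)[C@@]2(C=O)[C@@H](C(C)C)CC[C@@]21CC[C@@H]2C[C@H]1C2(C)C
F8 | step 10 | 2-bromo-2-methylpentan-3-one | CCC(=O)C(C)(C)Br
F9 | step 3 | spiro 1-pyrazoline (Ca–N=N–Cd–C2) | CC1(C)OC(=O)C2(C(=O)O1)N=NC[C@@]23CC[C@@H]4C[C@H]3C4(C)C
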